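The runs are simulated with constants of no real substance; noise was put on by code.

The north-west run, charged with 1.00 M of starting material, stands at 0.244 M of product after 6.0 min and 0.252 M after 9.5 min. The south run has the same charge and is asked about at 19 min.

| flask | starting material | time |
|---|---|---|
| north-west | 1.00 M |  |
| south-east | 0.500 M |  |
| south-west | 1.50 M |  |
| south | 1.00 M | 19 min |

| north-west run: time / min | north-west run: [product] / M | south-east run: time / min | south-east run: [product] / M | south-west run: time / min | south-west run: [product] / M |
|---|---|---|---|---|---|
| 0.34 | 0.001 | 0.34 | 0.014 | 0.34 | 0.028 |
| 1.0 | 0.055 | 1.0 | 0.009 | 1.0 | 0.122 |
| 2.0 | 0.119 | 2.0 | 0.029 | 2.0 | 0.249 |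
| 3.1 | 0.172 | 3.1 | 0.040 | 3.1 | 0.341 |
| 4.5 | 0.212 | 4.5 | 0.062 | 4.5 | 0.427 |
| 6.0 | 0.244 | 6.0 | 0.061 | 6.0 | 0.461 |
| 7.7 | 0.240 | 7.7 | 0.076 | 7.7 | 0.479 |
| 9.5 | 0.252 | 9.5 | 0.071 | 9.5 | 0.500 |

(scatter of a reading: 0.008 M)

- the exponent of [starting material] in the starting rate at the charge of the north-west run (at the point where two percent of the starting material have become product) (one fixed amount of product, the same in the runs compared)
- product in the south run at 19 min, as a share of the starting material charged
- which of these the readings show (the substrate is lost by itself / the substrate pairs with itself / the product speeds the reaction / nothing beyond the main steps)

- Overall: starting material -> product.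
- Constant volume, constant temperature.
- An order is taken over about fifteen percent of the charge, up and down.

Two chemists argue over these runs. The first holds that this is a plain second-order reaction that merely slows. The north-west slope between 1.0 min and 2.0 min gives him a constant of 0.0640 M^-1 min^-1, which puts the south run at 54.9% of its charge at 19 min.

The second answers that his curve needs 0.378 M in the north-west run at 9.5 min, and the flask reads less, 0.252 M. She sets a first-order loss of starting material against second-order making, so that making over loss equals the amount present divided by one fixed amount. That amount is the crossing concentration, where the two run level, and the selectivity for product at any moment is amount/(amount + crossing).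

I side with her and reckon it roughly. The share falls as the starting material falls, so I take the share at half the charge as the mean. The last south-west reading, at 9.5 min, stands at 33.3% of its charge, and taken as that run's end it gives a crossing of 1.50 M. The south run then comes to 25.0%. For the order, I read the product at 2.0 min in the south-west and north-west runs and get 1.82, though that is taken at a fixed time and not at a fixed amount of product.

The forecast gives an order of 2, a share of 26.3% and the verdict "the substrate is lost by itself", seeing “second-order product formation competing with first-order loss of substrate”.

The simulation gives an order of 1.4, which is lower than my reading, a share of 25.8%, and the verdict "the substrate is lost by itself".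

    2 starting material ⇌ intermediate + starting material (0.1278 M⁻¹ min⁻¹, 0.05172 M⁻¹ min⁻¹)
    intermediate → product (1.968 min⁻¹)
    starting material → decomposed substrate (0.1638 min⁻¹)

Carried to the south-east run, the crossing gives 0.0714 M of product, and the last reading there is 0.071 M. The south run's charge lies below the crossing, and the loss of starting material to decomposed substrate is the main reason for its low share. With that step taken away, the south run gives 70.0% in place of 25.8%, and there the first chemist's picture of a reaction that merely slows has its ground, though the apparent order without the step is 1.3, not second. The step costs 44 percentage points, which is 60% of what is missing.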